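The route rests on cutting the benzylic C7–C8 bond (ArCH2–CH). The four-carbon core C9–C8–C8'–C9' is mapped onto the ring of (5R)-5-(l-menthyloxy)-2(5H)-furanone. Both syringyl rings come from one aldehyde, used once as a lithiated dithioacetal and once as a benzyl bromide. In one flask the carbanion adds to C8'; the resulting enolate, already carrying one aryl half, is benzylated at C8. The step exploits the C2-symmetric 2,3-dibenzylbutane-1,4-diol unit, in which C8 is α and C8' β to a latent C9 carbonyl. It builds the whole skeleton and sets both stereocentres by relay from the acetal carbon. Sulfur, benzyl and menthyl groups then leave reductively.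

Key step: step 5

Assumption: lignan numbering is used (C7/C7' benzylic CH2, C8/C8' stereogenic CH, C9/C9' CH2OH), and compound 6, the crystalline l-menthol acetal of 5-hydroxy-2(5H)-furanone, is taken as a catalogue chiral building block.

Step 1
Reactants: 1 syringaldehyde (4-hydroxy-3,5-dimethoxybenzaldehyde)
Product: 2 4-(benzyloxy)-3,5-dimethoxybenzaldehyde
Conditions: BnBr, K2CO3, DMF, 60 °C
Reagents that add atoms: benzyl bromide, BrCc1ccccc1
Why: Williamson ether synthesis on the acidic phenol; the benzyl ether masks the OH against n-BuLi and PBr3 in later steps, and no stereocentre is formed.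

Step 2
Reactants: 2 4-(benzyloxy)-3,5-dimethoxybenzaldehyde
Product: 3 4-(benzyloxy)-3,5-dimethoxybenzaldehyde bis(phenylthio)acetal
Conditions: PhSH (2.1 equiv), BF3·OEt2 (cat.), CH2Cl2, 0 °C → rt
Reagents that add atoms: benzenethiol, Sc1ccccc1
Why: Lewis-acid-catalysed dithioacetalisation of an aromatic aldehyde turns the formyl carbon (future C7') into a carbon acid whose anion is soft enough for 1,4-addition.

Step 3
Reactants: 2 4-(benzyloxy)-3,5-dimethoxybenzaldehyde
Product: 4 4-(benzyloxy)-3,5-dimethoxybenzyl alcohol
Conditions: NaBH4, MeOH–THF, 0 °C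
Reagents that add atoms: none
Why: Borohydride reduction of an aromatic aldehyde to the benzylic alcohol, with all ether groups inert.

Step 4
Reactants: 4 4-(benzyloxy)-3,5-dimethoxybenzyl alcohol
Product: 5 4-(benzyloxy)-3,5-dimethoxybenzyl bromide
Conditions: PBr3, Et2O, 0 °C; used freshly prepared
Reagents that add atoms: phosphorus tribromide, BrP(Br)Br
Why: Bromination of a primary benzylic alcohol with PBr3 (SN2 displacement of the phosphite ester by bromide) is fast at 0 °C for this electron-rich system and leaves the aryl ethers intact.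

Step 5
Reactants: 3 4-(benzyloxy)-3,5-dimethoxybenzaldehyde bis(phenylthio)acetal; 6 (5R)-5-[(1R,2S,5R)-menthyloxy]-2(5H)-furanone; 5 4-(benzyloxy)-3,5-dimethoxybenzyl bromide
Product: 9 (3R,4R,5R)-3-[4-(benzyloxy)-3,5-dimethoxybenzyl]-4-{[4-(benzyloxy)-3,5-dimethoxyphenyl]bis(phenylthio)methyl}-5-(l-menthyloxy)dihydrofuran-2(3H)-one, via lithiated dithioacetal 7 (not isolated), via lithium enolate 8 (not isolated)
Conditions: 3, n-BuLi, THF, −78 °C; then 6, −78 °C; then 5, DMPU, −78 °C → rt
Reagents that add atoms: none
Why: n-BuLi deprotonates 3 to the sulfur-stabilised benzylic carbanion 7, which adds 1,4 to butenolide 6 (C7'–C8' bond), and the lithium enolate 8 so formed, which already holds one aryl half and the whole C4 core, displaces bromide from 5 in an SN2 C-alkylation that forms the C7–C8 bond and unites the two halves. The closest known reaction type is the tandem conjugate addition–enolate alkylation (three-component Michael/alkylation) of lithiated aryl dithioacetals with butenolides, a standard entry to trans-dibenzylbutyrolactone lignans. No ring is closed; the existing five-membered lactone ring serves only as a temporary stereochemical template. C4 (future C8') is set by attack of 7 on the ring face anti to the C5 menthyloxy group, and C3 (future C8) is set by approach of 5 anti to the very bulky C4 bis(phenylthio)benzyl group, which should give the 3,4-trans-4,5-trans (3R,4R,5R) isomer, also the thermodynamically preferred one at the epimerisable C3. The step needs 1,4- over 1,2-addition, secured by the soft, hindered, charge-delocalised carbanion, and C-mono-alkylation over O-alkylation, retro-Michael cleavage or proton exchange, secured by the reactive benzylic bromide, the DMPU-activated lithium enolate and the shielding of the remaining C3–H in 9.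

Step 6
Reactants: 9 tandem adduct
Product: 10 (3R,4R,5R)-3,4-bis(4-hydroxy-3,5-dimethoxybenzyl)-5-(l-menthyloxy)dihydrofuran-2(3H)-one
Conditions: Raney Ni (W-2, large excess), H2 (1 atm), EtOH, reflux
Reagents that add atoms: none
Why: Raney nickel hydrogenolysis (Mozingo-type reductive desulfurisation) cleaves both benzylic C–S bonds and, under hydrogen, also the two aryl benzyl ethers, while the lactone, the acetal and the three ring stereocentres are not touched because none of them bears sulfur or is benzylic.

Step 7
Reactants: 10 bis-phenol menthyloxy lactone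
Product: 11 (2R,3R)-2,3-bis(4-hydroxy-3,5-dimethoxybenzyl)butane-1,4-diol (5,5'-dimethoxysecoisolariciresinol)
Conditions: LiAlH4 (excess), THF, 0 °C → reflux, argon; aqueous Rochelle salt work-up, pH brought to about 5
Reagents that add atoms: none
Why: Hydride reduction of a γ-alkoxylactone (pseudo-ester) takes the lactone carbonyl to C9H2OH, the liberated hemiacetal alkoxide expels menthoxide, and the resulting aldehyde is reduced at once to C9'H2OH, so C8 and C8' should keep their R configuration, the free phenols merely consuming hydride as phenoxides.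

Compound list
1 | syringaldehyde | COc1cc(C=O)cc(OC)c1O | starting material
2 | 4-(benzyloxy)-3,5-dimethoxybenzaldehyde | COc1cc(C=O)cc(OC)c1OCc1ccccc1 | intermediate
3 | 4-(benzyloxy)-3,5-dimethoxybenzaldehyde bis(phenylthio)acetal | COc1cc(C(Sc2ccccc2)Sc2ccccc2)cc(OC)c1OCc1ccccc1 | intermediate
4 | 4-(benzyloxy)-3,5-dimethoxybenzyl alcohol | COc1cc(CO)cc(OC)c1OCc1ccccc1 | intermediate
5 | 4-(benzyloxy)-3,5-dimethoxybenzyl bromide | COc1cc(CBr)cc(OC)c1OCc1ccccc1 | intermediate
6 | (5R)-5-[(1R,2S,5R)-menthyloxy]-2(5H)-furanone | C[C@@H]1CC[C@H]([C@@H](C1)O[C@H]2C=CC(=O)O2)C(C)C | starting material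
7 | lithiated dithioacetal, [4-(benzyloxy)-3,5-dimethoxyphenyl]bis(phenylthio)methyllithium (not isolated) | [Li]C(Sc1ccccc1)(Sc1ccccc1)c1cc(OC)c(OCc2ccccc2)c(OC)c1 | intermediate
8 | lithium enolate of the (4R,5R) Michael adduct (not isolated) | C[C@@H]1CC[C@H]([C@@H](C1)O[C@@H]2OC(O[Li])=C[C@H]2C(Sc3ccccc3)(Sc3ccccc3)c3cc(OC)c(OCc4ccccc4)c(OC)c3)C(C)C | intermediate
9 | (3R,4R,5R) tandem adduct, 3,4-trans-4,5-trans | C[C@@H]1CC[C@H]([C@@H](C1)O[C@@H]2OC(=O)[C@H](Cc3cc(OC)c(OCc4ccccc4)c(OC)c3)[C@H]2C(Sc3ccccc3)(Sc3ccccc3)c3cc(OC)c(OCc4ccccc4)c(OC)c3)C(C)C | intermediate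
10 | (3R,4R,5R)-3,4-bis(4-hydroxy-3,5-dimethoxybenzyl)-5-(l-menthyloxy)dihydrofuran-2(3H)-one | C[C@@H]1CC[C@H]([C@@H](C1)O[C@@H]2OC(=O)[C@H](Cc3cc(OC)c(O)c(OC)c3)[C@H]2Cc3cc(OC)c(O)c(OC)c3)C(C)C | intermediate
11 | (2R,3R)-5,5'-dimethoxysecoisolariciresinol | COc1cc(C[C@@H](CO)[C@H](CO)Cc2cc(OC)c(O)c(OC)c2)cc(OC)c1O | target

Total step count: 7. Longest linear sequence: 6 (steps 1, 3, 4, 5, 6, 7).

Steps most likely to fail

Step 5. The SN2 benzylation at the hindered α-carbon is slow. Enolate 8 may therefore be lost to retro-Michael cleavage or proton exchange on warming, and the electron-rich bromide may decompose before it reacts. The fallback sets out from 8 (made from 3 and 6 as before) and traps it at −78 °C with aldehyde 2 instead of bromide 5. This aldol addition is much faster, forms the same C7–C8 bond and again occurs anti to the C4 substituent. It should give the (3S,4R,5R) aldol adduct F1 as a mixture at the C7 carbinol, which does not matter. Raney Ni/H2 in EtOH should then remove sulfur and benzyl groups to give the 7-hydroxy bis-phenol F2. Hydrogenolysis of its p-hydroxybenzylic alcohol (H2, Pd/C, EtOH–AcOH) brings the material back to the route at 10. Steps 3 and 4 become unnecessary.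

Step 6. Cleavage of the benzyl ethers may stall on the sulfided nickel surface, the electron-rich rings may be partly saturated, or the phenolic product may stay adsorbed on the metal. The fallback sets out from 9 and separates the two tasks. Nickel boride (NiCl2·6H2O, NaBH4, MeOH–THF, 0 °C) should remove only sulfur and give the di-O-benzyl lactone acetal F3. LiAlH4 in THF should then give the di-O-benzyl diol F4. Hydrogenolysis on sulfur-free material (H2, Pd/C, EtOAc–EtOH) returns to the route at 11.

Step 7. Reduction may stall at the lactol stage at the acetal carbon, and the polyphenolic tetraol may be retained on aluminium salts during work-up. The fallback sets out from 10 and avoids aluminium. NaBH4 in aqueous ethanolic KOH under argon opens the pseudo-ester, releases menthol and reduces the unmasked aldehyde. Acidification with HCl then closes the ring to the (3R,4R)-trans-lactone F5, which can be purified. LiBH4 in THF–MeOH should reduce F5 to the diol, returning to the route at 11. Boron residues are removed by co-evaporation with methanol.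

Further compounds
F1 | step 5 | (3S,4R,5R)-3-{[4-(benzyloxy)-3,5-dimethoxyphenyl](hydroxy)methyl}-4-{[4-(benzyloxy)-3,5-dimethoxyphenyl]bis(phenylthio)methyl}-5-(l-menthyloxy)dihydrofuran-2(3H)-one, C7 epimer mixture | C[C@@H]1CC[C@H]([C@@H](C1)O[C@@H]2OC(=O)[C@H](C(O)c3cc(OC)c(OCc4ccccc4)c(OC)c3)[C@H]2C(Sc3ccccc3)(Sc3ccccc3)c3cc(OC)c(OCc4ccccc4)c(OC)c3)C(C)C
F2 | step 5 | (3S,4R,5R)-3-[hydroxy(4-hydroxy-3,5-dimethoxyphenyl)methyl]-4-(4-hydroxy-3,5-dimethoxybenzyl)-5-(l-menthyloxy)dihydrofuran-2(3H)-one, C7 epimer mixture | C[C@@H]1CC[C@H]([C@@H](C1)O[C@@H]2OC(=O)[C@H](C(O)c3cc(OC)c(O)c(OC)c3)[C@H]2Cc3cc(OC)c(O)c(OC)c3)C(C)C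
F3 | step 6 | (3R,4R,5R)-3,4-bis[4-(benzyloxy)-3,5-dimethoxybenzyl]-5-(l-menthyloxy)dihydrofuran-2(3H)-one | C[C@@H]1CC[C@H]([C@@H](C1)O[C@@H]2OC(=O)[C@H](Cc3cc(OC)c(OCc4ccccc4)c(OC)c3)[C@H]2Cc3cc(OC)c(OCc4ccccc4)c(OC)c3)C(C)C
F4 | step 6 | (2R,3R)-2,3-bis[4-(benzyloxy)-3,5-dimethoxybenzyl]butane-1,4-diol | COc1cc(C[C@@H](CO)[C@H](CO)Cc2cc(OC)c(OCc3ccccc3)c(OC)c2)cc(OC)c1OCc1ccccc1
F5 | step 7 | (3R,4R)-3,4-bis(4-hydroxy-3,5-dimethoxybenzyl)dihydrofuran-2(3H)-one | O=C1OC[C@H](Cc2cc(OC)c(O)c(OC)c2)[C@H]1Cc1cc(OC)c(O)c(OC)c1
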